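The numbers in the tables stem from a simulated flask for substances that don't exist.

Time is the gap here: Monday's flask is followed to 25.0 min, and the question stands at 2.0 h.

| setting | Monday's | Friday's | flask |
|---|---|---|---|
| left-handed substrate | 0.050 M | 0.050 M | 0.050 M |
| right-handed substrate | 0.050 M | 0.050 M | 0.050 M |
| partner | 1.2 equiv | 1.8 equiv | 1.20 equiv |
| free catalyst | 2 mol% | 2 mol% | 2 mol% |
| remark | the very flask that is asked about, followed so far | run made earlier |  |
| time |  |  | 2.0 h |

| run | time / min | left-handed substrate / % | right-handed substrate / % | left-handed product / % |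
|---|---|---|---|---|
| Monday's | 4.00 | 48.3 | 47.9 | 1.1 |
| Monday's | 8.00 | 47.6 | 46.3 | 2.2 |
| Monday's | 12.0 | 46.9 | 45.9 | 2.1 |
| Monday's | 15.0 | 46.4 | 44.9 | 3.0 |
| Monday's | 20.0 | 46.3 | 44.3 | 3.9 |
| Monday's | 25.0 | 45.9 | 43.8 | 4.1 |
| Friday's | 10.0 | 47.1 | 45.3 | 3.9 |
| Friday's | 15.0 | 45.8 | 44.4 | 4.3 |
| Friday's | 25.0 | 44.3 | 42.1 | 5.3 |
| Friday's | 40.0 | 44.3 | 41.0 | 6.4 |
| Friday's | 80.0 | 42.2 | 38.9 | 8.4 |
| Friday's | 120 | 42.0 | 37.9 | 9.4 |

(each reading ± 0.3 percentage points)

- part of the left-handed substrate and right-handed substrate charged together that has reacted at 2.0 h
- excess of left-handed product over right-handed product in the product at 2.0 h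
- excess of right-handed substrate over left-handed substrate among what is left of the two at 2.0 h

- free catalyst is single-handed; left-handed substrate and right-handed substrate are mirror images of each other, charged as a racemate, each of them at the stated concentration
- an excess is below zero if the other one leads

The percentages count both substrates together, so each substrate starts at half of the total. I divide by that and work with the fraction left, f. Friday's last row gives s = 1.59, where s, the selectivity factor, is ln f of the right-handed substrate over ln f of the left-handed substrate. Monday's last row reads 1.55, close to it.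

But s gives no clock. At 25.0 min, Monday's ln f of the left-handed substrate is 0.707 of Friday's. I assume that this ratio lasts to 2.0 h. Then Monday's flask keeps f = 88.4 % of the left-handed substrate, and f to the power s gives 82.2 % of the right-handed substrate. So I reckon c = 14.7 % and eS = −3.63 %. If I count what the two substrates lose as product, the same f give eP = −21.1 %.

The forecast gives c 16 %, eP −9 % and eS −4.3 %, on the ground that “Right substrate is consumed about 1.5 times faster than left”; its c stands above mine, and its eP stands above mine.

Monday's flask gives c 17.2 %, eP −8.22 % and eS −4.48 %. My eP lies below the value of Monday's flask. In that flask left-handed product and right-handed product turn into each other, and a net 0.973 % of the two substrates charged has gone from right-handed product to left-handed product. My c falls short: 87 % of the left-handed charge stands unbound, not 88.4 %. Put to the power s, that fraction gives 80.1 %, and the flask holds 79 % of the right-handed substrate.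

    free catalyst → spent catalyst (k = 0.320 h⁻¹)
    partner + catalyst intermediate B → free catalyst + right-handed product (k = 780 M⁻¹ h⁻¹)
    free catalyst + right-handed substrate ⇌ catalyst intermediate B (K = 95.0 M⁻¹, k = 9900 M⁻¹ h⁻¹)
    left-handed product ⇌ right-handed product (k = 0.330 h⁻¹)
    partner + catalyst intermediate A → free catalyst + left-handed product (k = 1700 M⁻¹ h⁻¹)
    2 partner → self-condensation product (k = 45.0 M⁻¹ h⁻¹)
    free catalyst + left-handed substrate ⇌ catalyst intermediate A (K = 24.0 M⁻¹, k = 39000 M⁻¹ h⁻¹)

In the neighbour flask with 1.2 mol% of free catalyst, 91 % of the left-handed substrate stands at 2.0 h, so s gives 86.1 % of the right-handed substrate. That flask holds 86 %.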